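**Retrosynthetic overview**
- Target ⇐ the tris-silylated (R)-ester, by buffered global desilylation and oxidation of the unveiled ring A hydroquinone to the quinone.
- (R)-ester ⇐ racemic benzylic carbinol + 3-methylbut-2-enoic acid, by an enantioselective dynamic kinetic O-acylation; this C–O bond formation sets the only stereocentre.
- Racemic carbinol ⇐ tris-silyl ether, lithiated ortho to its single OMe group, + 4-methylpent-3-enal.
- Tris-silyl ether ⇐ naphthazarin monomethyl ether (reductive silylation) ⇐ naphthazarin (mono-O-methylation). The early OMe fixes the final OMe/OH pattern and directs the metalation.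
- No ring is formed: both carbocycles are bought intact as naphthazarin.

Assumption: the stereocentre is (R) as read from the SMILES (shikonin series), and naphthazarin, 4-methylpent-3-en-1-ol and 3-methylbut-2-enoic acid are taken as inexpensive catalogue chemicals.

**Route**

Step 1
Reactants: 1 naphthazarin (5,8-dihydroxynaphthalene-1,4-dione)
Product: 2 5-hydroxy-8-methoxynaphthalene-1,4-dione
Conditions: MeI (5 equiv), Ag2O (0.6 equiv), CHCl3, rt, dark, 24–48 h; chromatography (dimethyl ether and 1 removed)
Reagents that add atoms: iodomethane, CI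
Why: Ag2O-promoted Williamson-type O-methylation of one of two equivalent peri-hydroxyls, which can be stopped at the monoether because the remaining OH is a strongly chelated, less acidic juglone-type phenol.

Step 2
Reactants: 2 5-hydroxy-8-methoxynaphthalene-1,4-dione
Product: 4 1,4,5-tris(tert-butyldimethylsilyloxy)-8-methoxynaphthalene, via 8-methoxynaphthalene-1,4,5-triol 3 (not isolated)
Conditions: H2 (1 atm), Pd/C, THF, rt, 20 min; filter under Ar; TBSOTf (3.6 equiv), Et3N, CH2Cl2, 0 °C → rt
Reagents that add atoms: tert-butyldimethylsilyl trifluoromethanesulfonate, CC(C)(C)[Si](C)(C)OS(=O)(=O)C(F)(F)F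
Why: Catalytic hydrogenation of the quinone to the hydroquinone followed at once by silyl ether formation with the powerful silyl triflate, which traps the aromatic triol (and any keto tautomer, as its silyl enol ether) as the same tris-silyl ether.

Step 3
Reactants: 5 4-methylpent-3-en-1-ol
Product: 6 4-methylpent-3-enal
Conditions: Dess–Martin periodinane, CH2Cl2, 0 °C → rt; pentane, filtration through Florisil; used cold as a solution
Reagents that add atoms: none
Why: Dess–Martin oxidation is near-neutral and gives the β,γ-unsaturated aldehyde without moving the double bond into conjugation.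

Step 4
Reactants: 4 1,4,5-tris(tert-butyldimethylsilyloxy)-8-methoxynaphthalene; 6 4-methylpent-3-enal
Product: 8 racemic 1-[1-methoxy-4,5,8-tris(tert-butyldimethylsilyloxy)naphthalen-2-yl]-4-methylpent-3-en-1-ol, via aryllithium 7 (not isolated)
Conditions: s-BuLi (1.15 equiv), TMEDA, THF, −78 → −45 °C; then 6 (1.5 equiv), −78 °C; H2O quench; chromatography on Et3N-deactivated silica
Reagents that add atoms: none
Why: Directed ortho-metalation at the only ring C–H next to OMe (every other ortho position is shielded by a bulky, non-directing OTBS group), then 1,2-addition of the aryllithium to the aldehyde; the new carbinol centre is formed racemic.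

Step 5
Reactants: 8 racemic 1-[1-methoxy-4,5,8-tris(tert-butyldimethylsilyloxy)naphthalen-2-yl]-4-methylpent-3-en-1-ol; 9 3-methylbut-2-enoic acid
Product: 10 (1R)-1-[1-methoxy-4,5,8-tris(tert-butyldimethylsilyloxy)naphthalen-2-yl]-4-methylpent-3-en-1-yl 3-methylbut-2-enoate
Conditions: 9 (1.5 equiv), ClCO2i-Pr, N-methylmorpholine, toluene, 0 °C, cannula-filtered (mixed carbonate); then 8, (η5-C5Ph5)Ru(CO)2Cl (5 mol %), KOt-Bu (5 mol %), (R)-benzotetramisole (5 mol %), toluene/t-amyl alcohol 1:1, 10 °C, 24–48 h
Reagents that add atoms: none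
Why: Proposed new method: a dynamic kinetic asymmetric O-acylation that joins two catalysts. The divalent ruthenium alkoxide (η5-C5Ph5)Ru(CO)2(OR), formed from the chloride and KOt-Bu, racemises the electron-rich benzylic carbinol by reversible β-hydride elimination and re-addition. In parallel, (R)-benzotetramisole attacks the enoyl carbonyl of the mixed carbonate to give a senecioyl isothiouronium ion. This ion acylates the (R)-carbinol by 1,2-addition (conjugate addition is blocked by the β,β-dimethyl terminus), selected by cation–π stacking of the naphthalene on the catalyst as in 1-arylalkanol resolutions. The carbonate leaving group collapses to CO2 and i-PrOH, so no carboxylate poisons ruthenium. Formation of the ester C–O bond is the enantio-determining event and fixes the (R) centre. The closest known reaction types are the non-enzymatic ruthenium/chiral-DMAP dynamic kinetic resolution of aryl alkyl carbinols with acetyl isopropyl carbonate and the isothiourea-catalysed kinetic resolution of benzylic alcohols with anhydrides.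

Step 6
Reactants: 10 (1R)-1-[1-methoxy-4,5,8-tris(tert-butyldimethylsilyloxy)naphthalen-2-yl]-4-methylpent-3-en-1-yl 3-methylbut-2-enoate
Product: 12 (1R)-1-(4-hydroxy-1-methoxy-5,8-dioxo-5,8-dihydronaphthalen-2-yl)-4-methylpent-3-en-1-yl 3-methylbut-2-enoate (the target, CNP0130192.1), via hydroquinone triol 11 (not isolated)
Conditions: TBAF, AcOH (1:1, 3.5 equiv), THF, 0 °C, Ar; then Ag2O (1.1 equiv), 0 °C → rt
Reagents that add atoms: none
Why: Acetic acid-buffered fluoride desilylation spares the ester and the acid- and base-labile benzylic C–O bond, and Ag2O then dehydrogenates only the ring A hydroquinone to the quinone; ring B keeps its OMe and its now hydrogen-bonded peri-OH, and the stereocentre is untouched.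

**Compound list**
1 | naphthazarin (5,8-dihydroxynaphthalene-1,4-dione) | O=C1C=CC(=O)c2c(O)ccc(O)c12 | starting material
2 | 5-hydroxy-8-methoxynaphthalene-1,4-dione | COc1ccc(O)c2C(=O)C=CC(=O)c12 | intermediate
3 | 8-methoxynaphthalene-1,4,5-triol | COc1ccc(O)c2c(O)ccc(O)c12 | intermediate
4 | 1,4,5-tris(tert-butyldimethylsilyloxy)-8-methoxynaphthalene | COc1ccc(O[Si](C)(C)C(C)(C)C)c2c(O[Si](C)(C)C(C)(C)C)ccc(O[Si](C)(C)C(C)(C)C)c12 | intermediate
5 | 4-methylpent-3-en-1-ol | CC(C)=CCCO | starting material
6 | 4-methylpent-3-enal | CC(C)=CCC=O | intermediate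
7 | [1-methoxy-4,5,8-tris(tert-butyldimethylsilyloxy)naphthalen-2-yl]lithium | COc1c([Li])cc(O[Si](C)(C)C(C)(C)C)c2c(O[Si](C)(C)C(C)(C)C)ccc(O[Si](C)(C)C(C)(C)C)c12 | intermediate
8 | racemic 1-[1-methoxy-4,5,8-tris(tert-butyldimethylsilyloxy)naphthalen-2-yl]-4-methylpent-3-en-1-ol | COc1c(C(O)CC=C(C)C)cc(O[Si](C)(C)C(C)(C)C)c2c(O[Si](C)(C)C(C)(C)C)ccc(O[Si](C)(C)C(C)(C)C)c12 | intermediate
9 | 3-methylbut-2-enoic acid (senecioic acid) | CC(C)=CC(=O)O | starting material
10 | (1R)-1-[1-methoxy-4,5,8-tris(tert-butyldimethylsilyloxy)naphthalen-2-yl]-4-methylpent-3-en-1-yl 3-methylbut-2-enoate | COc1c([C@@H](CC=C(C)C)OC(=O)C=C(C)C)cc(O[Si](C)(C)C(C)(C)C)c2c(O[Si](C)(C)C(C)(C)C)ccc(O[Si](C)(C)C(C)(C)C)c12 | intermediate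
11 | (1R)-1-(4,5,8-trihydroxy-1-methoxynaphthalen-2-yl)-4-methylpent-3-en-1-yl 3-methylbut-2-enoate | COc1c([C@@H](CC=C(C)C)OC(=O)C=C(C)C)cc(O)c2c(O)ccc(O)c12 | intermediate
12 | (1R)-1-(4-hydroxy-1-methoxy-5,8-dioxo-5,8-dihydronaphthalen-2-yl)-4-methylpent-3-en-1-yl 3-methylbut-2-enoate | COc1c([C@@H](CC=C(C)C)OC(=O)C=C(C)C)cc(O)c2c1C(=O)C=CC2=O | target

**Totals**
Total step count: 6. Longest linear sequence: 5 (steps 1, 2, 4, 5, 6).

**Three steps most likely to fail**

Step 5 (the proposed dynamic kinetic acylation). The two catalysts may not tolerate each other, the bulky tris-silyloxynaphthyl group may erode the selectivity, or the enoyl donor may deconjugate. The fallback uses known chemistry and sets out from 8. Dess–Martin oxidation gives the ketone 1-[1-methoxy-4,5,8-tris(tert-butyldimethylsilyloxy)naphthalen-2-yl]-4-methylpent-3-en-1-one F1. Corey–Bakshi–Shibata reduction ((S)-Me-CBS oxazaborolidine, catecholborane, toluene, −78 °C; the aryl group is the large group) gives the carbinol (1R)-1-[1-methoxy-4,5,8-tris(tert-butyldimethylsilyloxy)naphthalen-2-yl]-4-methylpent-3-en-1-ol F2. Steglich esterification of this with 9 (DCC, DMAP, CH2Cl2, 0 °C) comes back to the route at 10.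

Step 4 (ortho-lithiation and addition). Deprotonation may be slow or unselective next to the crowded silyl ethers, a silyl group may migrate, or the aryllithium may enolise aldehyde 6. The fallback sets out from 4 and replaces deprotonation by electrophilic halogenation and halogen–metal exchange. NBS (MeCN/CH2Cl2, −20 °C) brominates the most activated, least hindered position next to OMe to give 2-bromo-1-methoxy-4,5,8-tris(tert-butyldimethylsilyloxy)naphthalene F3. Bromine–lithium exchange (t-BuLi, 2 equiv, Et2O, −78 °C) comes back to the route at 7; if enolisation of 6 is the problem, 7 is transmetalated with CeCl3 before the aldehyde is added.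

Step 6 (global desilylation and oxidation). The free, very electron-rich triol 11 could lose the benzylic ester (ionisation or vinylogous elimination) before it is oxidised. The fallback sets out from 10 and oxidises first. (NH4)2Ce(NO3)6 (MeCN/H2O, 0 °C, 10 min) converts the unhindered bis-silyloxy ring A directly into the quinone; ring B is protected by its flanked OMe and the electron-withdrawing acyloxyalkyl group. This gives (1R)-1-[4-(tert-butyldimethylsilyloxy)-1-methoxy-5,8-dioxo-5,8-dihydronaphthalen-2-yl]-4-methylpent-3-en-1-yl 3-methylbut-2-enoate F4. Its remaining silyl ether is then cleaved with TBAF/AcOH (THF, 0 °C), coming back to the route at 12.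

**Further compounds**
F1 | step 5 | 1-[1-methoxy-4,5,8-tris(tert-butyldimethylsilyloxy)naphthalen-2-yl]-4-methylpent-3-en-1-one | COc1c(C(=O)CC=C(C)C)cc(O[Si](C)(C)C(C)(C)C)c2c(O[Si](C)(C)C(C)(C)C)ccc(O[Si](C)(C)C(C)(C)C)c12
F2 | step 5 | (1R)-1-[1-methoxy-4,5,8-tris(tert-butyldimethylsilyloxy)naphthalen-2-yl]-4-methylpent-3-en-1-ol | COc1c([C@@H](CC=C(C)C)O)cc(O[Si](C)(C)C(C)(C)C)c2c(O[Si](C)(C)C(C)(C)C)ccc(O[Si](C)(C)C(C)(C)C)c12
F3 | step 4 | 2-bromo-1-methoxy-4,5,8-tris(tert-butyldimethylsilyloxy)naphthalene | COc1c(Br)cc(O[Si](C)(C)C(C)(C)C)c2c(O[Si](C)(C)C(C)(C)C)ccc(O[Si](C)(C)C(C)(C)C)c12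
F4 | step 6 | (1R)-1-[4-(tert-butyldimethylsilyloxy)-1-methoxy-5,8-dioxo-5,8-dihydronaphthalen-2-yl]-4-methylpent-3-en-1-yl 3-methylbut-2-enoate | COc1c([C@@H](CC=C(C)C)OC(=O)C=C(C)C)cc(O[Si](C)(C)C(C)(C)C)c2c1C(=O)C=CC2=O
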